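It is impossible for the free catalyst in the maple flask, joining one to one, to use up the added ligand, since there is more ligand than catalyst: the ligand is 3.25% of the left-handed substrate, the catalyst 0.87 mol%.

common to all: left-handed substrate 0.012 M; right-handed substrate 0.012 M; free catalyst 0.87 mol%; added ligand 0.39 mM

| run | partner | racemization catalyst | remark | time |
|---|---|---|---|---|
| maple | 2.5 equiv | 18 mol% | the very flask that is asked about, followed so far |  |
| birch | 2.5 equiv | 36 mol% | run made earlier |  |
| flask | 2.50 equiv | 18 mol% |  | 4.0 h |

| run | time / min | left-handed product / % | right-handed substrate / % |
|---|---|---|---|
| maple | 15.0 | 2.0 | 49.6 |
| maple | 30.0 | 4.7 | 48.1 |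
| maple | 40.0 | 5.1 | 47.7 |
| maple | 60.0 | 7.1 | 47.1 |
| maple | 80.0 | 7.7 | 46.0 |
| birch | 20.0 | 3.3 | 48.7 |
| birch | 40.0 | 5.8 | 47.5 |
| birch | 60.0 | 6.9 | 46.8 |
| birch | 80.0 | 8.3 | 46.2 |
| birch | 90.0 | 8.6 | 45.2 |

(each reading ± 0.3 percentage points)

- free catalyst is single-handed; left-handed substrate and right-handed substrate are mirror images of each other, charged as a racemate, each of them at the stated concentration
- the reaction counts as stopped when no species that holds the left-handed substrate and right-handed substrate together changes by six tenths of a point or more over the second half of the time

- the state of affairs at 4.0 h: stopped, and by what, or still going (the partner has run out first / it is still moving / forward and back rates have come level / all of the left-handed substrate has reacted / no working catalyst is left)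
- amount of left-handed product at 4.0 h, in percent of the left-handed substrate and right-handed substrate together charged
- amount of right-handed substrate at 4.0 h, in percent of the left-handed substrate and right-handed substrate together charged
- amount of left-handed product if the flask were left three thousand times as long, in percent of the left-handed substrate and right-handed substrate together charged

I fold these charges into one number, the blocking ratio, meaning added ligand per free catalyst charged: 3.74. Above one, the ligand has enough to tie up the whole catalyst, but whether it does depends on how tightly it binds, and the charges don't say that. Even then it loses just 26.7% of itself, so I freeze its level, and with it the working share of catalyst. I leave the racemization catalyst out of the number, since birch, with twice as much, reads 8.3% left-handed product at 80.0 min against 7.7% in maple at 80.0 min.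

If the ligand binds tightly, the ratio reads as a slow, steady flask, and if one number were enough, the product would rise in a straight line. It doesn't: in maple the slope after 30.0 min is 0.383 of the slope before it, as a reading, while the right-handed substrate still reads 46.0%. So something besides the block is falling, and these readings don't show what. I commit to a flask that is slow but still moving at 4.0 h.

The forecast says it is still moving, with 10.3% left-handed product, 44.9% right-handed substrate and 11% in the long run. On the slowing it says: “The cause is therefore loss of catalyst activity or an early equilibrium, and these data cannot separate the two”.

The flask gives it is still moving, with 13.3% left-handed product, 43.4% right-handed substrate and 20.1% in the long run.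

    racemization catalyst → spent catalyst (k = 2.20 × 10⁻⁶ /s)
    left-handed substrate + racemization catalyst ⇌ right-handed substrate + racemization catalyst, rate k2*[racemization catalyst]*[left-handed substrate] forward; the back reaction follows from the equilibrium constant (k = 0.340 /M/s)
    free catalyst + added ligand ⇌ idle complex, settled at all times (K = 47000 /M)
    2 partner → self-condensation product (k = 0.00830 /M/s)
    partner + free catalyst + left-handed substrate → free catalyst + left-handed product (k = 350 /M²/s)
    partner + free catalyst + right-handed substrate → free catalyst + right-handed product (k = 3.60 /M²/s)

At a blocking ratio of 3.74, the joining of free catalyst and added ligand is the main reason for the slowness: the idle complex, an off-cycle form, holds 93.2% of the catalyst, and without that joining conversion goes from 13.5% to 68.1%. Free catalyst stays at 6.78% from 0.400 h to 40.0 h, while the partner falls to 9.79% of its charge at 4.00 h. A neighbour flask with added ligand cut to 0.817% of the left-handed substrate has a ratio of 0.939; there the idle complex holds 61.4% and left-handed product reaches 45.2%.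

The readings were computed from invented constants, and the scatter is random.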